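(All runs come from a simulation from invented constants.)

The amounts to follow in this flask are the fractions left: equal charges of left-handed and right-handed substrate meet one single-handed catalyst and one partner, and each substrate is counted against its own charge.

| flask | left-handed substrate | right-handed substrate | partner | precatalyst | impurity | remark | time |
|---|---|---|---|---|---|---|---|
| theta | 0.56 M | 0.56 M | 1.1 equiv | 1 mol% | 1.1 mM | run made earlier |  |
| beta | 0.88 M | 0.88 M | 1.1 equiv | 1 mol% | 1.1 mM | run made earlier |  |
| alpha | 0.40 M | 0.40 M | 1.1 equiv | 1 mol% | 2.2 mM | run made earlier |  |
| flask | 0.40 M | 0.40 M | 1.10 equiv | 1 mol% | 1.1 mM |  | 8.0 min |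

| run | time / min | right-handed substrate / % | left-handed substrate / % |
|---|---|---|---|
| theta | 2.00 | 47.1 | 7.1 |
| theta | 4.00 | 47.2 | 2.3 |
| theta | 6.00 | 46.4 | 0.7 |
| theta | 8.00 | 46.4 | 0.7 |
| theta | 10.0 | 45.0 | 1.4 |
| beta | 0.833 | 47.8 | 6.5 |
| beta | 2.50 | 46.2 | 1.5 |
| beta | 4.00 | 45.6 | 0.3 |
| beta | 6.00 | 44.0 | 0.8 |
| beta | 10.0 | 45.8 | 0 |
| alpha | 0.833 | 50.3 | 39.3 |
| alpha | 1.33 | 49.2 | 33.5 |
| alpha | 2.50 | 48.8 | 19.9 |
| alpha | 5.00 | 48.0 | 7.7 |
| alpha | 10.0 | 47.2 | 2.2 |

(standard deviation of a reading: 0.5 percentage points)

- free catalyst is single-handed; left-handed substrate and right-handed substrate are mirror images of each other, charged as a racemate, each of them at the stated concentration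
- candidate steps: partner + free catalyst + left-handed substrate -> free catalyst + left-handed product; partner + free catalyst + right-handed substrate -> free catalyst + right-handed product; partner + precatalyst -> free catalyst + spent reagent; free catalyst + impurity -> spent catalyst

- whether the excess of right-handed substrate over left-handed substrate among what is left of the two reaches 80% by 8.0 min (no / yes)
- the highest excess of right-handed substrate over left-handed substrate among what is left of the two up to 8.0 min

Step 1. Free catalyst and partner enter both rates alike, so they cancel in the ratio of the rates. You can therefore divide ln(fraction of left-handed substrate left) by ln(fraction of right-handed substrate left) and expect a constant, however the catalyst varies. The alpha run at 5.00 min has fractions 15.4% and 96.0%, which gives 45.8, the selectivity factor. It is a loose reading, since the right-handed substrate has lost 2 percentage points against a scatter of 0.5 points.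

Step 2. An excess of 80% means left-handed over right-handed equals 0.111. The factor places that crossing at a left-handed fraction of 10.6%. The curve starts at zero excess and climbs steeply, reaching 32.7% where the left-handed fraction is 0.5.

Step 3. Now the clock. The impurity removes free catalyst one for one, so of 4.00 mM precatalyst charged this flask keeps 2.90 mM as precatalyst and free catalyst together, and the alpha run 1.80 mM. If pace follows surviving catalyst, this flask runs 1.61 times the alpha pace, more than the 1.25 needed to pass the alpha reading at 10.0 min by 8.0 min. That reading is 4.40% left, below the crossing. So I reckon yes, crossing near 4.03 min, and still rising at the end, with an excess near 91.0% at that fraction.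

Step 4. The forecast says yes and 91%: “so the excess climbs steadily”.

Step 5. The flask gives yes, with a top of 92.0%.

    partner + free catalyst + left-handed substrate → free catalyst + left-handed product (k = 61.0 L² mol⁻² s⁻¹)
    partner + free catalyst + right-handed substrate → free catalyst + right-handed product (k = 1.30 L² mol⁻² s⁻¹)
    partner + precatalyst → free catalyst + spent reagent (k = 0.0260 L mol⁻¹ s⁻¹)
    free catalyst + impurity → spent catalyst (k = 100 L mol⁻¹ s⁻¹)

At 8.00 min the flask holds 3.9% of its left-handed charge. Put through the selectivity factor, that fraction gives 93.1% of the right-handed charge, and the flask holds 93%. In the beta run at 2.50 min, the left-handed fraction of 3.00% gives the right-handed substrate as 46.3% of the two together, and the reading is 46.2%.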